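Readings and results were generated by integration from invented constants.

Summer and dawn climb slowly, so their books are short; what we watch on repeating birch and elm is whether the hot start of elm keeps them. The solid electrophile is the limiting reagent (0.50 M, against 0.900 M of nucleophile), so each mole charged is booked as undissolved, dissolved or target.

| setting | summer | dusk | dawn | birch | elm |
|---|---|---|---|---|---|
| solid electrophile | 0.50 M | 0.50 M | 0.50 M | 0.50 M | 0.50 M |
| nucleophile | 0.90 M | 0.90 M | 1.8 M | 0.900 M | 0.900 M |
| free base | 0.38 M | 0.56 M | 0.75 M | 0.750 M | 0.750 M |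
| temperature | −40 °C | −15 °C | −40 °C |  |  |
| remark | run made earlier | run made earlier | run made earlier | at −35 °C throughout | at 5 °C until 15 min, from then on at −35 °C |
| time |  |  |  | 250 min | 80 min |

| run | time / min | target / % |
|---|---|---|
| summer | 60.0 | 0.2 |
| summer | 150 | 1.7 |
| summer | 180 | 2.8 |
| summer | 300 | 4.6 |
| summer | 360 | 5.5 |
| summer | 480 | 6.9 |
| dusk | 10.0 | 1.6 |
| dusk | 15.0 | 2.7 |
| dusk | 20.0 | 4.6 |
| dusk | 40.0 | 10.3 |
| dusk | 50.0 | 12.3 |
| dusk | 80.0 | 20.6 |
| dusk | 150 | 36.8 |
| dawn | 40.0 | 0.9 |
| dawn | 80.0 | 1.8 |
| dawn | 150 | 3.7 |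
| dawn | 240 | 6.8 |
| dawn | 480 | 14.0 |

(scatter of a reading: 0.3 percentage points)

- at the start none of the solid electrophile is in solution
- what has only dissolved of solid electrophile counts as not reacted

- the flask that ends with the higher amount of target, in percent of the solid electrophile charged, or "neither" when 2 percentage points or less lies between them (birch / elm / neither)
- final target, as a percentage of the solid electrophile charged, in birch
- final target, as a percentage of the solid electrophile charged, in elm

We take dissolving as fast and the solution as holding a plateau of electrophile while solid remains, so target climbs in a straight line. Dawn's late slope is 2.28 times summer's, with [nucleophile] twice and [free base] twice what summer had. These two runs cannot part the two changes, so we assume the rise belongs to the nucleophile.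

Summer's late stretch then reads 7.59 × 10⁻⁵ min⁻¹ per [nucleophile]. Dusk bends, so we read its early stretch: 0.00161 min⁻¹, with a lag of 4.48 min. Together these two readings give an activation energy of 61.2 kJ mol⁻¹. So at −35 °C the constant is 1.47 × 10⁻⁴ min⁻¹, and 0.0125 min⁻¹ at 5 °C is our ceiling constant, the rate of target per [nucleophile] at the plateau.

The ledger for birch books 6.51% as target and 93.5% as undissolved or dissolved. Elm books 23.7% as target while hot and 1.72% while cold, which leaves 74.6% undissolved or dissolved.

The forecast, on the ground that “The rate is nearly constant after a short lag”, gave 11% for birch, above our figure, 26% for elm against our 25.4%, and elm as the flask with more.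

The flasks give 6.72% in birch and 17.8% in elm, so elm ends higher.

    electrophile + nucleophile → acid set free + target (k = 9.15 × 10⁻⁴ L mol⁻¹ s⁻¹, Ea = 63.0 kJ mol⁻¹)
    nucleophile + acid set free ⇌ protonated nucleophile, settled at all times (K = 45.8 L mol⁻¹, ΔH = −41.0 kJ mol⁻¹)
    acid set free + free base ⇌ salt of the base, settled at all times (K = 17000 L mol⁻¹, ΔH = −63.0 kJ mol⁻¹)
    free base ⇌ dormant form (K = 0.560, k = 0.0222 s⁻¹, Ea = 66.0 kJ mol⁻¹, ΔH = 38.0 kJ mol⁻¹)
    target ⇌ isomer of the product (K = 1.30, k = 5.29 × 10⁻⁴ s⁻¹, Ea = 90.0 kJ mol⁻¹, ΔH = −39.0 kJ mol⁻¹)
    solid electrophile ⇌ electrophile, rate k6*(cs6 - [electrophile]) while solid is left; crystals form when [electrophile] > cs6 (solubility = 0.280 M, k = 0.00227 s⁻¹)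
    (constants at 5 °C)

At 15.0 min, the change of temperature, elm held 39.2% as electrophile, less than the 55.8% it held at 80.0 min. At 15.0 min target and isomer of the product in elm came to 19.2%, less than the 23.7% booked for the hot stretch. For a neighbour of elm charged with 0.23 M of nucleophile, the same ledger with the ceiling constant books 6.49%; the computed flask gives 5.05%.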